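**Retrosynthetic overview**
1. Target 8 (1R,2R, threo) ⇒ racemic keto enal 6: one reductive step sets C7 and C8 together by dynamic kinetic resolution and also takes CHO to CH2OH.
2. 6 ⇒ keto aldehyde 5 by a two-carbon Wittig homologation that sets the E-alkene.
3. 5 ⇒ α-bromo ketone 2 + syringaldehyde 3: the 8–O–4′ C(sp3)–O aryl ether bond, the only fragment union (SN2).
4. 2 ⇒ 3′,4′,5′-trimethoxypropiophenone 1 by α-bromination.
5. No ring is formed; both benzene rings are bought intact.

Assumption: 3′,4′,5′-trimethoxypropiophenone (1) is bought as a catalogue building block, as are syringaldehyde, Ph3P=CHCHO and RuCl[(S,S)-TsDPEN](p-cymene).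

**Step 1**
Reactants: 1 1-(3,4,5-trimethoxyphenyl)propan-1-one
Product: 2 rac-2-bromo-1-(3,4,5-trimethoxyphenyl)propan-1-one
Conditions: CuBr2 (2.1 equiv), EtOAc/CHCl3 1:1, reflux, 4 h
Reagents that add atoms: copper(II) bromide, [Cu+2].[Br-].[Br-]
Why: King–Ostrum α-bromination through the copper enolate is selective for the α-carbon of aryl ketones, and the acyl group deactivates the ring against nuclear bromination; the new centre is racemic on purpose.

**Step 2**
Reactants: 2 rac-2-bromo-1-(3,4,5-trimethoxyphenyl)propan-1-one; 3 syringaldehyde (4-hydroxy-3,5-dimethoxybenzaldehyde)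
Product: 5 rac-3,5-dimethoxy-4-{[1-oxo-1-(3,4,5-trimethoxyphenyl)propan-2-yl]oxy}benzaldehyde, via potassium 4-formyl-2,6-dimethoxyphenolate 4 (not isolated)
Conditions: 3, K2CO3 (1.5 equiv), DMF, rt, 30 min; then 2 (1.05 equiv), rt → 50 °C, 12 h
Reagents that add atoms: none
Why: Williamson ether synthesis (SN2): K2CO3 deprotonates the acidic phenol but not the ketone, and the α-halo ketone is activated enough for the 2,6-disubstituted phenolate to form the 8–O–4′ C–O bond; the centre stays racemic.

**Step 3**
Reactants: 5 rac-3,5-dimethoxy-4-{[1-oxo-1-(3,4,5-trimethoxyphenyl)propan-2-yl]oxy}benzaldehyde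
Product: 6 rac-(E)-3-(3,5-dimethoxy-4-{[1-oxo-1-(3,4,5-trimethoxyphenyl)propan-2-yl]oxy}phenyl)prop-2-enal
Conditions: Ph3P=CHCHO (1.2 equiv), toluene, 85 °C, 16 h
Reagents that add atoms: (triphenylphosphoranylidene)acetaldehyde, O=CC=P(c1ccccc1)(c1ccccc1)c1ccccc1
Why: Wittig olefination with the stabilised formylmethylene ylide attacks the aryl aldehyde but not the hindered aryl ketone and gives the E-enal; only a small excess of ylide is used to limit a second homologation to the dienal.

**Step 4**
Reactants: 6 rac-(E)-3-(3,5-dimethoxy-4-{[1-oxo-1-(3,4,5-trimethoxyphenyl)propan-2-yl]oxy}phenyl)prop-2-enal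
Product: 8 (1R,2R)-2-{4-[(E)-3-hydroxyprop-1-en-1-yl]-2,6-dimethoxyphenoxy}-1-(3,4,5-trimethoxyphenyl)propan-1-ol, via keto allylic alcohol 7 (not isolated)
Conditions: RuCl[(S,S)-TsDPEN](p-cymene) (2 mol%), HCO2H (6 equiv)/DBU (7 equiv), MeCN, 40 °C, 24–48 h
Reagents that add atoms: none
Why: Proposed new method: dynamic kinetic resolution by Noyori–Ikariya asymmetric transfer hydrogenation of an acyclic α-aryloxy α-methyl aryl ketone, run together with 1,2-reduction of the enal. The outer-sphere Ru–H/N–H transfer reduces only polar C=O, so the aldehyde goes first to 7 and the styrenyl C=C is untouched. The slight excess of DBU epimerises C8 of 7 through its enolate (α-aryloxy ketone, estimated pKa about 21 in DMSO) faster than the electron-rich, branched ketone is reduced. The (S,S)-catalyst holds the aryl ring under the cymene (CH/π) and delivers hydride to the face that gives the 1R carbinol; this is the same spatial sense as (S)-1-phenylethanol, and the descriptor is R only because C8 outranks the aryl group. That face is the polar Felkin–Anh face (C–OAr anti to the incoming hydride) only for the (2R)-ketone, so the (R)-enantiomer is drained to the (1R,2R)-threo alcohol while the (S)-enantiomer keeps racemising. The closest known reactions are the DKR transfer hydrogenation of benzoin to (R,R)-hydrobenzoin with this same (S,S)-catalyst and of 2-substituted indanones and α-heteroatom β-keto esters; an acyclic α-aryloxy alkyl ketone activated by a single carbonyl has not been shown.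

**Compound list**
1 | 1-(3,4,5-trimethoxyphenyl)propan-1-one | CCC(=O)c1cc(OC)c(OC)c(OC)c1 | starting material
2 | rac-2-bromo-1-(3,4,5-trimethoxyphenyl)propan-1-one | CC(Br)C(=O)c1cc(OC)c(OC)c(OC)c1 | intermediate
3 | syringaldehyde (4-hydroxy-3,5-dimethoxybenzaldehyde) | COc1cc(C=O)cc(OC)c1O | starting material
4 | potassium 4-formyl-2,6-dimethoxyphenolate (not isolated) | [K+].COc1cc(C=O)cc(OC)c1[O-] | intermediate
5 | rac-3,5-dimethoxy-4-{[1-oxo-1-(3,4,5-trimethoxyphenyl)propan-2-yl]oxy}benzaldehyde | COc1cc(C(=O)C(C)Oc2c(OC)cc(C=O)cc2OC)cc(OC)c1OC | intermediate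
6 | rac-(E)-3-(3,5-dimethoxy-4-{[1-oxo-1-(3,4,5-trimethoxyphenyl)propan-2-yl]oxy}phenyl)prop-2-enal | COc1cc(C(=O)C(C)Oc2c(OC)cc(/C=C/C=O)cc2OC)cc(OC)c1OC | intermediate
7 | 2-{4-[(E)-3-hydroxyprop-1-en-1-yl]-2,6-dimethoxyphenoxy}-1-(3,4,5-trimethoxyphenyl)propan-1-one (racemic, C2 epimerising, not isolated) | COc1cc(C(=O)C(C)Oc2c(OC)cc(/C=C/CO)cc2OC)cc(OC)c1OC | intermediate
8 | (1R,2R)-2-{4-[(E)-3-hydroxyprop-1-en-1-yl]-2,6-dimethoxyphenoxy}-1-(3,4,5-trimethoxyphenyl)propan-1-ol | COc1cc([C@@H](O)[C@@H](C)Oc2c(OC)cc(/C=C/CO)cc2OC)cc(OC)c1OC | target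

**Step count and risks**
Total steps: 4. Longest linear sequence: 4 (1 → 2 → 5 → 6 → 8; syringaldehyde enters at step 2).

Most likely to fail, step 4 (the proposed new step). Racemisation of C8 may be too slow, which would leave a plain kinetic resolution. The Felkin preference may give only a moderate threo:erythro ratio. Some of the allylic alcohol may be formylated or the enal over-reduced. The fallback uses known chemistry only, sets out from 6 and comes back at 8. Compound 6 is reduced with NaBH4/15-crown-5 in i-PrOH/CH2Cl2 at −20 °C, a non-chelating, Felkin–Anh-controlled hydride delivery that I recall as threo-favouring for such α-aryloxy ketones and that also reduces the aldehyde 1,2. Any erythro isomer is removed on silica. The racemic threo alcohol, a 1:1 mixture of 8 and (1S,2S)-2-{4-[(E)-3-hydroxyprop-1-en-1-yl]-2,6-dimethoxyphenoxy}-1-(3,4,5-trimethoxyphenyl)propan-1-ol F1, is then resolved by preparative HPLC on an amylose tris(3,5-dimethylphenylcarbamate) phase to give 8 (at most 50%).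

Second, step 3. The electron-rich aldehyde may react slowly and the product enal may be homologated again to the dienal. The fallback sets out from 5 and comes back at 8. Compound 5 is treated with ethyl (triphenylphosphoranylidene)acetate (toluene, 60 °C) to give ethyl (E)-3-(3,5-dimethoxy-4-{[1-oxo-1-(3,4,5-trimethoxyphenyl)propan-2-yl]oxy}phenyl)prop-2-enoate F2, which cannot over-homologate. F2 is put through the step-4 conditions, where only the ketone reacts, to give ethyl (E)-3-(4-{[(1R,2R)-1-hydroxy-1-(3,4,5-trimethoxyphenyl)propan-2-yl]oxy}-3,5-dimethoxyphenyl)prop-2-enoate F3. DIBAL-H (3.5 equiv, CH2Cl2, −78 °C) then reduces the ester of F3 to the allylic alcohol 8. This also takes the enal out of the new step, at the cost of one extra step.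

Third, step 2. The phenolate is hindered and weakened by the para-formyl group, and the bromo ketone can eliminate or undergo Darzens-type reaction with the aldehyde. The fallback sets out from 2 and comes back at 6, replacing steps 2 and 3. Compound 2 is alkylated with bought 4-allyl-2,6-dimethoxyphenol (methoxyeugenol, a more nucleophilic phenol with no aldehyde; K2CO3, acetone, reflux) to give rac-2-(4-allyl-2,6-dimethoxyphenoxy)-1-(3,4,5-trimethoxyphenyl)propan-1-one F4. The allylarene of F4 is then oxidised with DDQ (2.2 equiv, dioxane/H2O, rt) by benzylic hydride abstraction, water capture and further oxidation to the E-enal 6.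

**Further compounds**
F1 | step 4 | (1S,2S)-2-{4-[(E)-3-hydroxyprop-1-en-1-yl]-2,6-dimethoxyphenoxy}-1-(3,4,5-trimethoxyphenyl)propan-1-ol | COc1cc([C@H](O)[C@H](C)Oc2c(OC)cc(/C=C/CO)cc2OC)cc(OC)c1OC
F2 | step 3 | rac-ethyl (E)-3-(3,5-dimethoxy-4-{[1-oxo-1-(3,4,5-trimethoxyphenyl)propan-2-yl]oxy}phenyl)prop-2-enoate | COc1cc(C(=O)C(C)Oc2c(OC)cc(/C=C/C(=O)OCC)cc2OC)cc(OC)c1OC
F3 | step 3 | ethyl (E)-3-(4-{[(1R,2R)-1-hydroxy-1-(3,4,5-trimethoxyphenyl)propan-2-yl]oxy}-3,5-dimethoxyphenyl)prop-2-enoate | COc1cc([C@@H](O)[C@@H](C)Oc2c(OC)cc(/C=C/C(=O)OCC)cc2OC)cc(OC)c1OC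
F4 | step 2 | rac-2-(4-allyl-2,6-dimethoxyphenoxy)-1-(3,4,5-trimethoxyphenyl)propan-1-one | COc1cc(C(=O)C(C)Oc2c(OC)cc(CC=C)cc2OC)cc(OC)c1OC
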